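The earlier runs and the new flask stem from a simulated flask with made-up constants; noise was put on by code.

Target is the product wanted, so the question for each flask is how much of the charge stands as target at the end.

| flask | substrate | other conformer | temperature | remark | time |
|---|---|---|---|---|---|
| autumn | 0.060 M | 0.12 M | 25 °C | run made earlier |  |
| midnight | 0.24 M | 0.12 M | 60 °C | run made earlier |  |
| winter | 0.12 M | 0.18 M | 25 °C | run made earlier |  |
| north-east | 0.12 M | 0.120 M | 60 °C |  | 30 min |
| south-west | 0.12 M | 0.120 M | 30 °C |  | 30 min |
| east | 0.12 M | 0.120 M | 90 °C |  | 30 min |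

| run | time / min | target / % | substrate / % |
|---|---|---|---|
| autumn | 30.0 | 0.2 | 33.3 |
| autumn | 60.0 | 0 | 33.6 |
| autumn | 80.0 | 0 | 32.8 |
| autumn | 120 | 0.2 | 32.7 |
| autumn | 150 | 0.6 | 31.7 |
| autumn | 180 | 0.1 | 32.2 |
| midnight | 5.00 | 1.0 | 64.1 |
| midnight | 10.0 | 2.1 | 61.2 |
| midnight | 15.0 | 3.9 | 58.4 |
| midnight | 20.0 | 5.5 | 54.7 |
| midnight | 25.0 | 4.2 | 53.4 |
| midnight | 30.0 | 5.5 | 49.5 |
| winter | 15.0 | 1.1 | 39.8 |
| winter | 30.0 | 0 | 39.7 |
| winter | 50.0 | 0.8 | 39.2 |
| winter | 80.0 | 0 | 39.3 |
| winter | 180 | 0.2 | 39.5 |

(scatter of a reading: 0.5 percentage points)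

- in a conversion other conformer counts as not yet reacted

- the flask that comes out highest in amount of target, in percent of the substrate and other conformer together charged, or "all alike" when all lie within 1.5 percentage points (north-east / south-west / east / all alike)
- target at the end, in percent of the substrate and other conformer together charged, north-east
- target at the end, in percent of the substrate and other conformer together charged, south-west
- target at the end, in percent of the substrate and other conformer together charged, east

*What do the cold runs say?* At 25 °C, autumn ends at 0.1 % target and winter at 0.2 %, both inside the scatter of 0.5 percentage points. South-west, at 30 °C, I therefore put close to zero.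

*What can be carried from the midnight run?* There substrate falls from 66.7 % of the charge to 49.5 % while target reaches 5.5 %. This gives φ = 32.0 %, where φ is target gained per substrate lost, the selectivity. It is a reading and carries the scatter. I freeze it and multiply it by whatever a flask loses.

*And north-east?* The midnight run lost 25.7 % of its substrate at the same temperature and time. North-east starts with half the charge as substrate, so my figure is 4.12 %.

*East?* Taking the forecast's factor of about 30, the 30 min of east at 90 °C counts as that many midnight runs. I assume that the charge in east, other conformer included, is converted and yields φ, which gives 32.0 % target.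

*Weak spot?* Other conformer was never read, and φ comes from a single temperature. At 90 °C it is a commitment, not a measurement.

The forecast says east comes highest, with 4.2 % in north-east, 0.1 % in south-west and 60 % in east: “There the conformers equilibrate and drain to target”. Its east figure stands above mine.

The flasks give east as highest, with 5.02 % in north-east, 0.211 % in south-west and 40.0 % in east.

    substrate ⇌ dormant form (K = 0.419, k = 0.0801 min⁻¹, Ea = 108 kJ mol⁻¹, ΔH = 6.00 kJ mol⁻¹)
    other conformer → isomer of the product (k = 0.120 min⁻¹, Ea = 112 kJ mol⁻¹)
    2 other conformer → homo dimer (k = 0.182 L mol⁻¹ min⁻¹, Ea = 78.0 kJ mol⁻¹)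
    substrate ⇌ other conformer (K = 2.40, k = 0.0384 min⁻¹, Ea = 119 kJ mol⁻¹, ΔH = −9.00 kJ mol⁻¹)
    substrate → target (k = 0.0728 min⁻¹, Ea = 95.0 kJ mol⁻¹)
    substrate + target → side product (k = 1.06 L mol⁻¹ min⁻¹, Ea = 69.0 kJ mol⁻¹)
    target ⇌ isomer of the product (K = 0.392, k = 0.0554 min⁻¹, Ea = 115 kJ mol⁻¹, ΔH = 16.0 kJ mol⁻¹)
    (constants at 90 °C)

East keeps 1.37 % substrate, 1.62 % other conformer and 1.22 % dormant form, so φ on the rest of the charge gives 30.7 % against the 40.0 % found. At 5.58 min in east, target is made 3.70 times faster than it is used up, net. At that moment in east, the forward step to isomer of the product, taken alone, uses target at 1.0 times the rate of the step with substrate to side product.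

In the neighbour of east charged with 0.20 M of substrate, 1.38 % substrate, 1.52 % other conformer and 1.28 % dormant form remain, so φ on the rest of the charge gives 30.7 %. That flask gives 33.6 %.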